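The 20-membered ring of pakyonol, a bis(bibenzyl) with two diaryl ethers, is opened at the ether between the oxygen on C3 of ring A (the methoxy ring) and C4 of ring B (the para-phenylene). The key step, a copper-mediated Chan–Lam–Evans macrocyclisation, joins this phenol oxygen to the boron-bearing ring B carbon and gives the natural product directly, without protecting groups. It exploits topology: the other free phenol, C3–OH of ring C, could reach C4 of ring B only through an impossible 10-membered cyclophane. The precursor is an open-chain bisphenol aryl pinacol boronate, assembled by SNAr, Heck and Wittig reactions and one threefold-duty hydrogenation.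

Key step: step 7

Ring labels: ring A = 3-aryloxy-4-methoxyphenyl ring; ring B = para-phenylene; ring C = 4-aryloxy-3-hydroxyphenyl ring; ring D = meta-phenylene. In each ring C1 is the carbon that carries the CH2CH2 link.
Assumption: 3-(benzyloxy)-4-fluorobenzaldehyde 2 is treated as a purchasable building block, as are 1, 4 and 7.
Remark: the E/Z mixture of 10 is carried on unseparated, because both isomers converge in step 6.

Step 1
Reactants: 1 3-iodophenol; 2 3-(benzyloxy)-4-fluorobenzaldehyde
Product: 3 3-(benzyloxy)-4-(3-iodophenoxy)benzaldehyde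
Conditions: K2CO3, DMF, 110 °C
Reagents that add atoms: none
Why: Nucleophilic aromatic substitution (SNAr), in which the para-formyl group stabilises the Meisenheimer intermediate so that the phenoxide of 1 displaces fluoride, while the aryl iodide is inert in the absence of a metal catalyst.

Step 2
Reactants: 4 3-(benzyloxy)-4-methoxybenzaldehyde
Product: 5 2-(benzyloxy)-4-ethenyl-1-methoxybenzene
Conditions: Ph3PCH3Br, KOtBu, THF, 0 °C to rt
Reagents that add atoms: methyltriphenylphosphonium bromide, C[P+](c1ccccc1)(c1ccccc1)c1ccccc1.[Br-]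
Why: Wittig methylenation of a non-enolisable aromatic aldehyde with the unstabilised ylide should be fast, and both aryl ethers are inert to the base.

Step 3
Reactants: 3 3-(benzyloxy)-4-(3-iodophenoxy)benzaldehyde; 5 2-(benzyloxy)-4-ethenyl-1-methoxybenzene
Product: 6 3-(benzyloxy)-4-{3-[(E)-2-(3-(benzyloxy)-4-methoxyphenyl)ethenyl]phenoxy}benzaldehyde
Conditions: Pd(OAc)2 (5 mol %), Bu4NCl, NaHCO3, DMF, 80 °C
Reagents that add atoms: none
Why: Mizoroki–Heck reaction under ligand-free Jeffery conditions, in which zerovalent palladium inserts into the C–I bond, the aryl group adds to the terminal alkene carbon and syn β-hydride elimination through the less crowded rotamer should give the E-stilbene, with the aldehyde and benzyl ethers as spectators.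

Step 4
Reactants: 7 2-[4-(bromomethyl)phenyl]-4,4,5,5-tetramethyl-1,3,2-dioxaborolane
Product: 8 triphenyl[4-(4,4,5,5-tetramethyl-1,3,2-dioxaborolan-2-yl)benzyl]phosphonium bromide
Conditions: PPh3, toluene, 110 °C
Reagents that add atoms: triphenylphosphine, c1ccc(cc1)P(c1ccccc1)c1ccccc1
Why: SN2 quaternisation of triphenylphosphine by a benzylic bromide, in which the neutral pinacol boronate does not take part and the salt should precipitate from toluene.

Step 5
Reactants: 6 3-(benzyloxy)-4-{3-[(E)-2-(3-(benzyloxy)-4-methoxyphenyl)ethenyl]phenoxy}benzaldehyde; 8 triphenyl[4-(4,4,5,5-tetramethyl-1,3,2-dioxaborolan-2-yl)benzyl]phosphonium bromide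
Product: 10 2-{4-[2-(3-(benzyloxy)-4-{3-[(E)-2-(3-(benzyloxy)-4-methoxyphenyl)ethenyl]phenoxy}phenyl)ethenyl]phenyl}-4,4,5,5-tetramethyl-1,3,2-dioxaborolane (E/Z mixture at the new alkene), via benzylidenephosphorane 9 (not isolated)
Conditions: 8 (1.3 equiv), KOtBu (1.25 equiv), THF, 0 °C; then 6, 0 °C to rt
Reagents that add atoms: none
Why: Wittig olefination with a semi-stabilised benzylic ylide, whose alkene geometry is of no consequence because the double bond is saturated in step 6, and the hindered pinacol boronate should tolerate a sub-stoichiometric charge of KOtBu at low temperature.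

Step 6
Reactants: 10 2-{4-[2-(3-(benzyloxy)-4-{3-[(E)-2-(3-(benzyloxy)-4-methoxyphenyl)ethenyl]phenoxy}phenyl)ethenyl]phenyl}-4,4,5,5-tetramethyl-1,3,2-dioxaborolane
Product: 11 5-{2-[3-(2-hydroxy-4-{2-[4-(4,4,5,5-tetramethyl-1,3,2-dioxaborolan-2-yl)phenyl]ethyl}phenoxy)phenyl]ethyl}-2-methoxyphenol
Conditions: H2 (1 atm), 10% Pd/C, EtOAc/EtOH, rt
Reagents that add atoms: none
Why: Heterogeneous catalytic hydrogenation over Pd/C should saturate both stilbene double bonds and hydrogenolyse both benzyl ethers in one operation, while the aryl pinacol boronate, the diaryl ether and the methyl ether are stable to these conditions.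

Step 7
Reactants: 11 5-{2-[3-(2-hydroxy-4-{2-[4-(4,4,5,5-tetramethyl-1,3,2-dioxaborolan-2-yl)phenyl]ethyl}phenoxy)phenyl]ethyl}-2-methoxyphenol
Product: 12 pakyonol
Conditions: Cu(OAc)2 (2 equiv), B(OH)3 (2 equiv), Et3N (5 equiv), 4 Å MS, MeCN, O2 (1 atm), 60 °C, syringe-pump addition of 11 (final 2 mM)
Reagents that add atoms: none
Why: Chan–Lam–Evans oxidative C–O coupling run as a macrocyclisation: the ring B aryl group is transmetalated from boron to divalent copper (boric acid binds the released pinacol, which otherwise hampers this step), the ring A phenoxide coordinates, oxidation to trivalent copper and reductive elimination form the O–C4(ring B) bond, and O2 returns copper to the divalent state. The closest known reaction type is the Cu(OAc)2-mediated diaryl ether macrocyclisation of phenol-tethered arylboronic acids and its boronic ester variant. The 20-membered ring is closed end to end by intramolecular O-arylation, an ipso substitution of boron at C4 of ring B, under pseudo-high dilution and helped by the four sp3 carbons of the two ethylene links that let the chain fold. No stereocenter is formed. The step needs chemoselectivity between two free phenols and cyclisation over chain growth: the ring C phenol could reach C4 of ring B only by closing a 10-membered ring that bridges a para-phenylene with six atoms, which is geometrically excluded, so only the ring A oxygen, an electron-rich ortho-methoxy phenol well suited to this coupling, can cyclise. Slow addition should keep intermolecular arylation of either phenol slow.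

Compound list
1 | 3-iodophenol | Oc1cccc(I)c1 | starting material
2 | 3-(benzyloxy)-4-fluorobenzaldehyde | O=Cc1ccc(F)c(OCc2ccccc2)c1 | starting material
3 | 3-(benzyloxy)-4-(3-iodophenoxy)benzaldehyde | O=Cc1ccc(Oc2cccc(I)c2)c(OCc2ccccc2)c1 | intermediate
4 | 3-(benzyloxy)-4-methoxybenzaldehyde | COc1ccc(C=O)cc1OCc1ccccc1 | starting material
5 | 2-(benzyloxy)-4-ethenyl-1-methoxybenzene | COc1ccc(C=C)cc1OCc1ccccc1 | intermediate
6 | 3-(benzyloxy)-4-{3-[(E)-2-(3-(benzyloxy)-4-methoxyphenyl)ethenyl]phenoxy}benzaldehyde | COc1ccc(/C=C/c2cccc(Oc3ccc(C=O)cc3OCc3ccccc3)c2)cc1OCc1ccccc1 | intermediate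
7 | 2-[4-(bromomethyl)phenyl]-4,4,5,5-tetramethyl-1,3,2-dioxaborolane | CC1(C)OB(OC1(C)C)c1ccc(CBr)cc1 | starting material
8 | triphenyl[4-(4,4,5,5-tetramethyl-1,3,2-dioxaborolan-2-yl)benzyl]phosphonium bromide | CC1(C)OB(OC1(C)C)c1ccc(C[P+](c2ccccc2)(c2ccccc2)c2ccccc2)cc1.[Br-] | intermediate
9 | [4-(4,4,5,5-tetramethyl-1,3,2-dioxaborolan-2-yl)benzylidene]triphenylphosphorane (not isolated) | CC1(C)OB(OC1(C)C)c1ccc(C=P(c2ccccc2)(c2ccccc2)c2ccccc2)cc1 | intermediate
10 | 2-{4-[2-(3-(benzyloxy)-4-{3-[(E)-2-(3-(benzyloxy)-4-methoxyphenyl)ethenyl]phenoxy}phenyl)ethenyl]phenyl}-4,4,5,5-tetramethyl-1,3,2-dioxaborolane; E at the ring D to ring A alkene, E/Z mixture at the ring B to ring C alkene | COc1ccc(/C=C/c2cccc(Oc3ccc(C=Cc4ccc(B5OC(C)(C)C(C)(C)O5)cc4)cc3OCc3ccccc3)c2)cc1OCc1ccccc1 | intermediate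
11 | 5-{2-[3-(2-hydroxy-4-{2-[4-(4,4,5,5-tetramethyl-1,3,2-dioxaborolan-2-yl)phenyl]ethyl}phenoxy)phenyl]ethyl}-2-methoxyphenol | COc1ccc(CCc2cccc(Oc3ccc(CCc4ccc(B5OC(C)(C)C(C)(C)O5)cc4)cc3O)c2)cc1O | intermediate
12 | pakyonol | COc1ccc2cc1Oc1ccc(cc1)CCc1ccc(c(O)c1)Oc1cccc(c1)CC2 | target

Total step count: 7. Longest linear sequence: 5 steps (steps 1, 3, 5, 6 and 7); steps 2 and 4 are side branches.

Steps most likely to fail

Step 7. The boronate may be lost by protodeboronation or by oxidation to the phenol before the ring closes, and chain growth by intermolecular O-arylation may outrun cyclisation. The fallback sets out from 6 and comes back at 12, closing the same O–C bond by an Ullmann reaction of an aryl bromide. Aldehyde 6 would be olefinated with (4-bromobenzylidene)triphenylphosphorane F1, made in the flask from commercial (4-bromobenzyl)triphenylphosphonium bromide and KOtBu in THF, to give 2-(benzyloxy)-1-{3-[(E)-2-(3-(benzyloxy)-4-methoxyphenyl)ethenyl]phenoxy}-4-[2-(4-bromophenyl)ethenyl]benzene F2. Diimide (TsNHNH2, NaOAc, aqueous THF, reflux) should saturate both alkenes without touching the C–Br bond and give 2-(benzyloxy)-1-{3-[2-(3-(benzyloxy)-4-methoxyphenyl)ethyl]phenoxy}-4-[2-(4-bromophenyl)ethyl]benzene F3. BCl3 with pentamethylbenzene (CH2Cl2, −78 °C) should remove both benzyl groups and spare the methyl ether, giving 5-[2-(3-{4-[2-(4-bromophenyl)ethyl]-2-hydroxyphenoxy}phenyl)ethyl]-2-methoxyphenol F4. An intramolecular Ullmann diaryl ether synthesis (CuI, N,N-dimethylglycine, Cs2CO3, dioxane, 100 °C, 2 mM) would then give 12; the same topological argument protects the ring C phenol.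

Step 5. tert-Butoxide or the ylide may bind to boron, which would stall the olefination or cleave the C–B bond. The fallback sets out from 6 and comes back at 11, bringing ring B in by a Heck reaction so that no boron-bearing ylide is needed. Aldehyde 6 would be methylenated (Ph3PCH3Br, KOtBu, THF) to 2-(benzyloxy)-1-{3-[(E)-2-(3-(benzyloxy)-4-methoxyphenyl)ethenyl]phenoxy}-4-ethenylbenzene F5. A Heck reaction of its terminal vinyl group with commercial 2-(4-iodophenyl)-4,4,5,5-tetramethyl-1,3,2-dioxaborolane (Pd(OAc)2, Bu4NCl, anhydrous NaHCO3, DMF, 80 °C; the weak, dry base should leave the boronate untransmetalated) would give the all-E isomer of 10, 2-{4-[(E)-2-(3-(benzyloxy)-4-{3-[(E)-2-(3-(benzyloxy)-4-methoxyphenyl)ethenyl]phenoxy}phenyl)ethenyl]phenyl}-4,4,5,5-tetramethyl-1,3,2-dioxaborolane F6. Hydrogenation under the conditions of step 6 then gives 11.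

Step 3. Arylation may occur at the internal carbon of the electron-rich styrene and give the branched isomer, and iodine may be lost reductively. The fallback sets out from 4 and 3 and comes back at 11, replacing the alkene by an alkyne so that no regiochemistry is at stake. Aldehyde 4 would be homologated by the Ohira–Bestmann reaction (dimethyl (1-diazo-2-oxopropyl)phosphonate, K2CO3, MeOH, rt) to 2-(benzyloxy)-4-ethynyl-1-methoxybenzene F7. Sonogashira coupling with 3 (Pd(PPh3)2Cl2, CuI, Et3N, THF, 50 °C) would give 3-(benzyloxy)-4-{3-[(3-(benzyloxy)-4-methoxyphenyl)ethynyl]phenoxy}benzaldehyde F8. Wittig reaction with ylide 9 as in step 5 would give 2-{4-[2-(3-(benzyloxy)-4-{3-[(3-(benzyloxy)-4-methoxyphenyl)ethynyl]phenoxy}phenyl)ethenyl]phenyl}-4,4,5,5-tetramethyl-1,3,2-dioxaborolane F9. Hydrogenation under the conditions of step 6 should reduce alkyne and alkene, cleave both benzyl ethers and give 11.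

Further compounds
F1 | step 7 | (4-bromobenzylidene)triphenylphosphorane | Brc1ccc(C=P(c2ccccc2)(c2ccccc2)c2ccccc2)cc1
F2 | step 7 | 2-(benzyloxy)-1-{3-[(E)-2-(3-(benzyloxy)-4-methoxyphenyl)ethenyl]phenoxy}-4-[2-(4-bromophenyl)ethenyl]benzene | COc1ccc(/C=C/c2cccc(Oc3ccc(C=Cc4ccc(Br)cc4)cc3OCc3ccccc3)c2)cc1OCc1ccccc1
F3 | step 7 | 2-(benzyloxy)-1-{3-[2-(3-(benzyloxy)-4-methoxyphenyl)ethyl]phenoxy}-4-[2-(4-bromophenyl)ethyl]benzene | COc1ccc(CCc2cccc(Oc3ccc(CCc4ccc(Br)cc4)cc3OCc3ccccc3)c2)cc1OCc1ccccc1
F4 | step 7 | 5-[2-(3-{4-[2-(4-bromophenyl)ethyl]-2-hydroxyphenoxy}phenyl)ethyl]-2-methoxyphenol | COc1ccc(CCc2cccc(Oc3ccc(CCc4ccc(Br)cc4)cc3O)c2)cc1O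
F5 | step 5 | 2-(benzyloxy)-1-{3-[(E)-2-(3-(benzyloxy)-4-methoxyphenyl)ethenyl]phenoxy}-4-ethenylbenzene | COc1ccc(/C=C/c2cccc(Oc3ccc(C=C)cc3OCc3ccccc3)c2)cc1OCc1ccccc1
F6 | step 5 | 2-{4-[(E)-2-(3-(benzyloxy)-4-{3-[(E)-2-(3-(benzyloxy)-4-methoxyphenyl)ethenyl]phenoxy}phenyl)ethenyl]phenyl}-4,4,5,5-tetramethyl-1,3,2-dioxaborolane | COc1ccc(/C=C/c2cccc(Oc3ccc(/C=C/c4ccc(B5OC(C)(C)C(C)(C)O5)cc4)cc3OCc3ccccc3)c2)cc1OCc1ccccc1
F7 | step 3 | 2-(benzyloxy)-4-ethynyl-1-methoxybenzene | COc1ccc(C#C)cc1OCc1ccccc1
F8 | step 3 | 3-(benzyloxy)-4-{3-[(3-(benzyloxy)-4-methoxyphenyl)ethynyl]phenoxy}benzaldehyde | COc1ccc(C#Cc2cccc(Oc3ccc(C=O)cc3OCc3ccccc3)c2)cc1OCc1ccccc1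
F9 | step 3 | 2-{4-[2-(3-(benzyloxy)-4-{3-[(3-(benzyloxy)-4-methoxyphenyl)ethynyl]phenoxy}phenyl)ethenyl]phenyl}-4,4,5,5-tetramethyl-1,3,2-dioxaborolane | COc1ccc(C#Cc2cccc(Oc3ccc(C=Cc4ccc(B5OC(C)(C)C(C)(C)O5)cc4)cc3OCc3ccccc3)c2)cc1OCc1ccccc1
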